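**Plan**

- Cuts, in retrosynthetic order: the three acetates; C4–CH3 (enol triflate of a C4 ketone); C1–C10 (seven-membered ring B); C5–C6 (union with cyclopent-2-enone); C14=C15 and C12–C13; C7–C11; C9–C10.
- Forward: a C6–C10 chain carrying a 2-bromoallylic silyl ether is joined to C11 by Ireland–Claisen rearrangement, the side chain is completed, cyclopent-2-enone (ring A, intact) is attached at C6, and ring B is closed last through C1–C10; C5 epimerisation, C4 methylation and acetylation follow.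
- Enabling feature: C4–C5–C1 of ring A are a latent 2-substituted cyclopent-2-enone whose α-carbon C5 carries the C6 carbinol (Morita–Baylis–Hillman pattern) and whose β-carbon is C1; the methylidene C10=C18 next to the C9 oxygen is what an α-oxygenated alkenyl radical leaves after 7-endo addition to C1.
- Stereochemistry: C9 by CBS reduction; C7 and C11 by chair Ireland–Claisen rearrangement with chirality transfer from (R,E)-pent-3-en-2-ol; C12 and C13 by Felkin-controlled syn γ-silyloxyallylation; C6 by Felkin-controlled aldol; C1 from the hydrogen-bonded C6 carbinol in the key step; C5 by equilibration to the trans ring fusion.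

Key step: step 16

Remark: skeleton numbering is used throughout: ring A (five-membered) is C1–C5 and ring B (seven-membered) is C1, C5–C10, with C1/C5 the ring fusion. C17 is the methyl on C4 and C18 the methylidene carbon on C10. The side chain on C7 is C11(C19H3)–C12–C13–C14=C15(C16H3)(C20H3). The β face is the face of the C6 hydroxyl. TBS = tert-butyldimethylsilyl, TES = triethylsilyl.

**Step 1**
Reactants: 1 (E)-pent-3-en-2-one
Product: 2 (2R,3E)-pent-3-en-2-ol
Conditions: (S)-2-methyl-CBS-oxazaborolidine (10 mol%), catecholborane, toluene, −78 °C; aq. NaOH work-up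
Reagents that add atoms: none
Why: Corey–Bakshi–Shibata reduction, in which the propenyl group acts as the large substituent so that the (S)-catalyst should deliver hydride to give the (R)-carbinol.

**Step 2**
Reactants: 2 (2R,3E)-pent-3-en-2-ol; 3 succinic anhydride
Product: 4 4-oxo-4-{[(2R,3E)-pent-3-en-2-yl]oxy}butanoic acid
Conditions: DMAP (cat.), Et3N, CH2Cl2, rt; acidic work-up
Reagents that add atoms: none
Why: DMAP-catalysed acylative ring opening of the cyclic anhydride by the secondary alcohol gives the half ester without touching the carbinol centre.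

**Step 3**
Reactants: 4 4-oxo-4-{[(2R,3E)-pent-3-en-2-yl]oxy}butanoic acid
Product: 5 (2R,3E)-pent-3-en-2-yl 4-[methoxy(methyl)amino]-4-oxobutanoate
Conditions: 1,1'-carbonyldiimidazole, CH2Cl2, rt; then MeNHOMe·HCl
Reagents that add atoms: N,O-dimethylhydroxylamine hydrochloride, CNOC.Cl
Why: Amide coupling through the acyl imidazolide (Weinreb amide formation) leaves the allylic ester untouched.

**Step 4**
Reactants: 5 (2R,3E)-pent-3-en-2-yl 4-[methoxy(methyl)amino]-4-oxobutanoate; 6 bromoethene (vinyl bromide)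
Product: 7 (2R,3E)-pent-3-en-2-yl 5-bromo-4-oxohex-5-enoate
Conditions: 6, LDA, THF/Et2O/pentane, −110 °C (forms 1-bromo-1-lithioethene); then 5, −110 °C; aq. NH4Cl
Reagents that add atoms: none
Why: Weinreb ketone synthesis, in which the chelated tetrahedral adduct stops the addition of 1-bromo-1-lithioethene at the ketone stage while the hindered secondary ester is inert at −110 °C.

**Step 5**
Reactants: 7 (2R,3E)-pent-3-en-2-yl 5-bromo-4-oxohex-5-enoate
Product: 8 (2R,3E)-pent-3-en-2-yl (4R)-5-bromo-4-hydroxyhex-5-enoate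
Conditions: (S)-2-methyl-CBS-oxazaborolidine (20 mol%), catecholborane, toluene, −78 °C
Reagents that add atoms: none
Why: Corey–Bakshi–Shibata reduction of an α-bromo enone, in which the bromoalkenyl group is the large substituent, should set the future C9 as (R).

**Step 6**
Reactants: 8 (2R,3E)-pent-3-en-2-yl (4R)-5-bromo-4-hydroxyhex-5-enoate
Product: 9 (2R,3E)-pent-3-en-2-yl (4R)-5-bromo-4-(TBS-oxy)hex-5-enoate
Conditions: TBSOTf, 2,6-lutidine, CH2Cl2, −78 °C
Reagents that add atoms: tert-butyldimethylsilyl triflate, CC(C)(C)[Si](C)(C)OS(=O)(=O)C(F)(F)F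
Why: Fast silylation of the secondary alcohol at low temperature traps the γ-hydroxy ester before it can lactonise.

**Step 7**
Reactants: 9 (2R,3E)-pent-3-en-2-yl (4R)-5-bromo-4-(TBS-oxy)hex-5-enoate
Product: 12 (2S,3S,4E)-2-[(2R)-3-bromo-2-(TBS-oxy)but-3-en-1-yl]-3-methylhex-4-enoic acid, via silyl ketene acetal 10 (not isolated), via trimethylsilyl ester 11 (not isolated)
Conditions: LDA (1.1 equiv), Me3SiCl (internal quench), THF, −78 °C to 40 °C; then 1 M HCl
Reagents that add atoms: none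
Why: Ireland–Claisen rearrangement, in which LDA in THF gives the E(O)-enolate and the chair transition state with the carbinol methyl equatorial transfers the (R)-carbinol chirality to C7 and C11 (C8 and C19 anti) and forms the E-alkene.

**Step 8**
Reactants: 12 (2S,3S,4E)-2-[(2R)-3-bromo-2-(TBS-oxy)but-3-en-1-yl]-3-methylhex-4-enoic acid
Product: 13 (2S,3S,4E)-2-[(2R)-3-bromo-2-(TBS-oxy)but-3-en-1-yl]-N-methoxy-N,3-dimethylhex-4-enamide
Conditions: 1,1'-carbonyldiimidazole, CH2Cl2, rt; then MeNHOMe·HCl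
Reagents that add atoms: N,O-dimethylhydroxylamine hydrochloride, CNOC.Cl
Why: Amide coupling through the acyl imidazolide masks C6 as a Weinreb amide that survives the side-chain chemistry and later gives the aldehyde in one step.

**Step 9**
Reactants: 13 (2S,3S,4E)-2-[(2R)-3-bromo-2-(TBS-oxy)but-3-en-1-yl]-N-methoxy-N,3-dimethylhex-4-enamide
Product: 14 (2S,3R)-2-[(2R)-3-bromo-2-(TBS-oxy)but-3-en-1-yl]-N-methoxy-N,3-dimethyl-4-oxobutanamide
Conditions: OsO4 (2 mol%), NaIO4, 2,6-lutidine, dioxane/H2O, rt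
Reagents that add atoms: sodium periodate, [Na+].[O-]I(=O)(=O)=O (oxygen transferred through OsO4)
Why: Lemieux–Johnson oxidative cleavage, in which OsO4 should select the electron-rich 1,2-disubstituted alkene over the electron-poor 2-bromoalkene and buffered conditions keep the α-methyl aldehyde from epimerising.

**Step 10**
Reactants: 15 allyl tert-butyldimethylsilyl ether
Product: 16 (Z)-tributyl[3-(TBS-oxy)prop-2-en-1-yl]stannane
Conditions: s-BuLi, THF, −78 °C; then Bu3SnCl
Reagents that add atoms: tributyltin chloride, CCCC[Sn](Cl)(CCCC)CCCC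
Why: Deprotonation of the allyl silyl ether gives the oxygen-coordinated (Z)-γ-silyloxyallyl anion, which is stannylated at the terminal carbon.

**Step 11**
Reactants: 14 (2S,3R)-2-[(2R)-3-bromo-2-(TBS-oxy)but-3-en-1-yl]-N-methoxy-N,3-dimethyl-4-oxobutanamide; 16 (Z)-tributyl[3-(TBS-oxy)prop-2-en-1-yl]stannane
Product: 17 (2S,3R,4S,5S)-2-[(2R)-3-bromo-2-(TBS-oxy)but-3-en-1-yl]-4-hydroxy-5-(TBS-oxy)-N-methoxy-N,3-dimethylhept-6-enamide
Conditions: BF3·OEt2, CH2Cl2, −78 °C; NaHCO3 quench at −78 °C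
Reagents that add atoms: none
Why: BF3-promoted γ-silyloxyallylstannane addition through an open transition state should give the syn C12/C13 diol pattern with Felkin–Anh attack on the α-methyl aldehyde (C11 methyl and C12 oxygen syn).

**Step 12**
Reactants: 17 (2S,3R,4S,5S)-2-[(2R)-3-bromo-2-(TBS-oxy)but-3-en-1-yl]-4-hydroxy-5-(TBS-oxy)-N-methoxy-N,3-dimethylhept-6-enamide
Product: 18 (2S,3R,4S,5S)-2-[(2R)-3-bromo-2-(TBS-oxy)but-3-en-1-yl]-4,5-bis(TBS-oxy)-N-methoxy-N,3-dimethylhept-6-enamide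
Conditions: TBSOTf, 2,6-lutidine, CH2Cl2, −78 to 0 °C
Reagents that add atoms: tert-butyldimethylsilyl triflate, CC(C)(C)[Si](C)(C)OS(=O)(=O)C(F)(F)F
Why: Silylation of the hindered C12 hydroxyl with the silyl triflate also prevents its lactonisation onto the Weinreb amide.

**Step 13**
Reactants: 18 (2S,3R,4S,5S)-2-[(2R)-3-bromo-2-(TBS-oxy)but-3-en-1-yl]-4,5-bis(TBS-oxy)-N-methoxy-N,3-dimethylhept-6-enamide
Product: 19 (2S,3R,4S,5S)-2-[(2R)-3-bromo-2-(TBS-oxy)but-3-en-1-yl]-4,5-bis(TBS-oxy)-N-methoxy-N,3,7-trimethyloct-6-enamide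
Conditions: second-generation Grubbs catalyst RuCl2(=CHPh)(PCy3)(H2IMes) (5 mol%), 2-methylbut-2-ene (solvent), 40 °C
Reagents that add atoms: 2-methylbut-2-ene, CC=C(C)C
Why: Olefin cross-metathesis of the terminal alkene with 2-methylbut-2-ene installs the isobutenyl end, the electron-poor 1,1-disubstituted bromoalkene being inert.

**Step 14**
Reactants: 19 (2S,3R,4S,5S)-2-[(2R)-3-bromo-2-(TBS-oxy)but-3-en-1-yl]-4,5-bis(TBS-oxy)-N-methoxy-N,3,7-trimethyloct-6-enamide
Product: 20 (2S,3R,4S,5S)-2-[(2R)-3-bromo-2-(TBS-oxy)but-3-en-1-yl]-4,5-bis(TBS-oxy)-3,7-dimethyloct-6-enal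
Conditions: i-Bu2AlH, THF, −78 °C; Rochelle salt work-up
Reagents that add atoms: none
Why: Hydride reduction of the Weinreb amide stops at the chelated hemiaminal and releases the C6 aldehyde on work-up.

**Step 15**
Reactants: 20 (2S,3R,4S,5S)-2-[(2R)-3-bromo-2-(TBS-oxy)but-3-en-1-yl]-4,5-bis(TBS-oxy)-3,7-dimethyloct-6-enal; 21 cyclopent-2-en-1-one
Product: 23 2-[(1R,2S,3R,4S,5S)-2-[(2R)-3-bromo-2-(TBS-oxy)but-3-en-1-yl]-4,5-bis(TBS-oxy)-1-hydroxy-3,7-dimethyloct-6-en-1-yl]cyclopent-2-en-1-one, via selenide aldol adduct 22 (not isolated)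
Conditions: PhSeH, n-BuLi, THF, −78 °C; 21; then 20, −78 °C; aq. NH4Cl; then mCPBA, CH2Cl2, −78 °C; i-Pr2NH, to 0 °C
Reagents that add atoms: none
Why: Selenolate-mediated Morita–Baylis–Hillman-type sequence, in which conjugate addition gives the ring-fixed E(O)-enolate, its Zimmerman–Traxler aldol addition with Felkin–Anh attack (C11 branch as the large group) sets C6, and selenoxide syn-elimination restores the enone.

**Step 16**
Reactants: 23 2-[(1R,2S,3R,4S,5S)-2-[(2R)-3-bromo-2-(TBS-oxy)but-3-en-1-yl]-4,5-bis(TBS-oxy)-1-hydroxy-3,7-dimethyloct-6-en-1-yl]cyclopent-2-en-1-one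
Product: 24 cis-fused ketol (1R,5S,6R,7S,9R)-9-(TBS-oxy)-6-hydroxy-10-methylidene-7-[(2R,3S,4S)-3,4-bis(TBS-oxy)-6-methylhept-5-en-2-yl]hydroazulen-4-one (skeleton numbering; H1 and H5 cis)
Conditions: (Me3Si)3SiH (1.5 equiv) and AIBN (0.3 equiv) added by syringe pump over 8 h, toluene (2 mM), 90 °C
Reagents that add atoms: none
Why: The silyl radical abstracts bromine from C10, the α-silyloxy alkenyl radical adds to the enone β-carbon C1, and the C5 α-keto radical so formed takes hydrogen from the silane to carry the chain. The closest known reaction type is the tin- or silane-mediated cyclisation of a bromoalkene-derived alkenyl radical onto an enone in the endo mode. Only ring B is closed, by 7-endo-trig attack; ring A is the cyclopentenone already present, and 6-exo attack at the fully substituted α-carbon C5 would give an unstabilised secondary radical. C1 is controlled by the C6 carbinol: the O6–H···O=C4 hydrogen bond of the ketol holds the C6–O bond in the enone plane, which places C7 and the tether on the β face about 60° from the C5=C1 bond, so C10 should be delivered to that face. C5 is formed by hydrogen transfer to the face away from the new ring carbons, which should give the cis ring fusion shown (any trans isomer is the desilyl form of 26 and converges after steps 17 and 18). The step needs ring closure to outrun direct reduction and 1,5-hydrogen transfer to C10 from C6–H or C11–H; high dilution with slow addition of the slow donor (Me3Si)3SiH, the activated acceptor and the C6–H bond pointing to the α face in the reactive rotamer should secure this.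

**Step 17**
Reactants: 24 cis-fused ketol
Product: 25 cis-fused TES ether (1R,5S,6R,7S,9R)-9-(TBS-oxy)-6-(TES-oxy)-10-methylidene-7-[(2R,3S,4S)-3,4-bis(TBS-oxy)-6-methylhept-5-en-2-yl]hydroazulen-4-one
Conditions: TESOTf, 2,6-lutidine, CH2Cl2, −78 °C
Reagents that add atoms: triethylsilyl triflate, CC[Si](CC)(CC)OS(=O)(=O)C(F)(F)F
Why: Silylation of the hindered C6 carbinol with the silyl triflate at low temperature blocks retro-aldol cleavage in the basic steps that follow.

**Step 18**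
Reactants: 25 cis-fused TES ether
Product: 26 trans-fused ketone (1R,5R,6R,7S,9R)-9-(TBS-oxy)-6-(TES-oxy)-10-methylidene-7-[(2R,3S,4S)-3,4-bis(TBS-oxy)-6-methylhept-5-en-2-yl]hydroazulen-4-one (H1 α, H5 β)
Conditions: DBU (0.3 equiv), toluene, 40 °C
Reagents that add atoms: none
Why: Base-mediated epimerisation through the C4–C5 enolate should favour the trans fusion, which puts the ring A carbonyl carbon C4 and the C6 silyloxy group trans on ring B, while E1cB loss of the silyloxy group is disfavoured because the ring holds the C6–O bond near the enolate plane.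

**Step 19**
Reactants: 26 trans-fused ketone
Product: 27 enol triflate (1R,5R,6R,7S,9R)-9-(TBS-oxy)-6-(TES-oxy)-10-methylidene-7-[(2R,3S,4S)-3,4-bis(TBS-oxy)-6-methylhept-5-en-2-yl]hydroazul-3-en-4-yl triflate
Conditions: KHMDS, THF, −78 °C; then N-(5-chloropyridin-2-yl)triflimide (Comins' reagent); aq. NH4Cl
Reagents that add atoms: N-(5-chloropyridin-2-yl)triflimide, FC(F)(F)S(=O)(=O)N(c1ccc(Cl)cn1)S(=O)(=O)C(F)(F)F
Why: Kinetic deprotonation at the unhindered C3 methylene followed by O-triflation (enol triflate formation) fixes the C3=C4 position without touching C5.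

**Step 20**
Reactants: 27 enol triflate
Product: 28 tetrasilyl ether (1R,5S,6R,7S,9R)-9-(TBS-oxy)-6-(TES-oxy)-4-methyl-10-methylidene-7-[(2R,3S,4S)-3,4-bis(TBS-oxy)-6-methylhept-5-en-2-yl]hydroazul-3-ene
Conditions: Fe(acac)3 (10 mol%), MeMgBr, THF/NMP, −30 °C
Reagents that add atoms: methylmagnesium bromide, C[Mg]Br
Why: Iron-catalysed cross-coupling of the alkenyl triflate with the methyl Grignard reagent installs C17 on the pre-set C3=C4 alkene.

**Step 21**
Reactants: 28 tetrasilyl ether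
Product: 29 tetraol (1R,5S,6R,7S,9R)-4-methyl-10-methylidene-7-[(2R,3S,4S)-3,4-dihydroxy-6-methylhept-5-en-2-yl]hydroazul-3-ene-6,9-diol
Conditions: Bu4NF, THF, 0 °C to rt
Reagents that add atoms: none
Why: Fluoride-mediated cleavage removes all four silyl ethers under conditions that leave the three alkenes and the allylic alcohols intact.

**Step 22**
Reactants: 29 tetraol
Product: 30 CNP0194318.1, the 9,12,13-triacetate of 29 (1R,5S,6R,7S,9R,11R,12S,13S)
Conditions: Ac2O, pyridine, CH2Cl2, 0 °C to rt (no DMAP)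
Reagents that add atoms: acetic anhydride, CC(=O)OC(C)=O
Why: Site-selective acetylation, in which the C9, C12 and C13 hydroxyls should react while the C6 hydroxyl, flanked by the ring-fusion methine C5 and the branched C7, stays free.

**Compound list**

1 | (E)-pent-3-en-2-one | C/C=C/C(C)=O | starting material
2 | (2R,3E)-pent-3-en-2-ol | C[C@@H](O)/C=C/C | intermediate
3 | succinic anhydride | O=C1CCC(=O)O1 | starting material
4 | 4-oxo-4-{[(2R,3E)-pent-3-en-2-yl]oxy}butanoic acid | OC(=O)CCC(=O)O[C@H](C)/C=C/C | intermediate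
5 | (2R,3E)-pent-3-en-2-yl 4-[methoxy(methyl)amino]-4-oxobutanoate | CON(C)C(=O)CCC(=O)O[C@H](C)/C=C/C | intermediate
6 | bromoethene (vinyl bromide) | C=CBr | starting material
7 | (2R,3E)-pent-3-en-2-yl 5-bromo-4-oxohex-5-enoate | C=C(Br)C(=O)CCC(=O)O[C@H](C)/C=C/C | intermediate
8 | (2R,3E)-pent-3-en-2-yl (4R)-5-bromo-4-hydroxyhex-5-enoate | C=C(Br)[C@H](O)CCC(=O)O[C@H](C)/C=C/C | intermediate
9 | (2R,3E)-pent-3-en-2-yl (4R)-5-bromo-4-(TBS-oxy)hex-5-enoate | C=C(Br)[C@H](O[Si](C)(C)C(C)(C)C)CCC(=O)O[C@H](C)/C=C/C | intermediate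
10 | (E)-trimethylsilyl ketene acetal of 9 | C=C(Br)[C@H](O[Si](C)(C)C(C)(C)C)C/C=C(/O[Si](C)(C)C)O[C@H](C)/C=C/C | intermediate
11 | trimethylsilyl ester of 12 | C=C(Br)[C@H](O[Si](C)(C)C(C)(C)C)C[C@@H]([C@@H](C)/C=C/C)C(=O)O[Si](C)(C)C | intermediate
12 | (2S,3S,4E)-2-[(2R)-3-bromo-2-(TBS-oxy)but-3-en-1-yl]-3-methylhex-4-enoic acid | C=C(Br)[C@H](O[Si](C)(C)C(C)(C)C)C[C@@H]([C@@H](C)/C=C/C)C(O)=O | intermediate
13 | (2S,3S,4E)-2-[(2R)-3-bromo-2-(TBS-oxy)but-3-en-1-yl]-N-methoxy-N,3-dimethylhex-4-enamide | C=C(Br)[C@H](O[Si](C)(C)C(C)(C)C)C[C@@H]([C@@H](C)/C=C/C)C(=O)N(C)OC | intermediate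
14 | (2S,3R)-2-[(2R)-3-bromo-2-(TBS-oxy)but-3-en-1-yl]-N-methoxy-N,3-dimethyl-4-oxobutanamide | C=C(Br)[C@H](O[Si](C)(C)C(C)(C)C)C[C@@H]([C@@H](C)C=O)C(=O)N(C)OC | intermediate
15 | allyl tert-butyldimethylsilyl ether | C=CCO[Si](C)(C)C(C)(C)C | starting material
16 | (Z)-tributyl[3-(TBS-oxy)prop-2-en-1-yl]stannane | CCCC[Sn](CCCC)(CCCC)C/C=C\O[Si](C)(C)C(C)(C)C | intermediate
17 | (2S,3R,4S,5S)-2-[(2R)-3-bromo-2-(TBS-oxy)but-3-en-1-yl]-4-hydroxy-5-(TBS-oxy)-N-methoxy-N,3-dimethylhept-6-enamide | C=C(Br)[C@H](O[Si](C)(C)C(C)(C)C)C[C@@H]([C@@H](C)[C@H](O)[C@H](C=C)O[Si](C)(C)C(C)(C)C)C(=O)N(C)OC | intermediate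
18 | (2S,3R,4S,5S)-2-[(2R)-3-bromo-2-(TBS-oxy)but-3-en-1-yl]-4,5-bis(TBS-oxy)-N-methoxy-N,3-dimethylhept-6-enamide | C=C(Br)[C@H](O[Si](C)(C)C(C)(C)C)C[C@@H]([C@@H](C)[C@H](O[Si](C)(C)C(C)(C)C)[C@H](C=C)O[Si](C)(C)C(C)(C)C)C(=O)N(C)OC | intermediate
19 | (2S,3R,4S,5S)-2-[(2R)-3-bromo-2-(TBS-oxy)but-3-en-1-yl]-4,5-bis(TBS-oxy)-N-methoxy-N,3,7-trimethyloct-6-enamide | C=C(Br)[C@H](O[Si](C)(C)C(C)(C)C)C[C@@H]([C@@H](C)[C@H](O[Si](C)(C)C(C)(C)C)[C@H](C=C(C)C)O[Si](C)(C)C(C)(C)C)C(=O)N(C)OC | intermediate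
20 | (2S,3R,4S,5S)-2-[(2R)-3-bromo-2-(TBS-oxy)but-3-en-1-yl]-4,5-bis(TBS-oxy)-3,7-dimethyloct-6-enal | C=C(Br)[C@H](O[Si](C)(C)C(C)(C)C)C[C@@H]([C@@H](C)[C@H](O[Si](C)(C)C(C)(C)C)[C@H](C=C(C)C)O[Si](C)(C)C(C)(C)C)C=O | intermediate
21 | cyclopent-2-en-1-one | O=C1C=CCC1 | starting material
22 | selenide aldol adduct: trans-3-(phenylselanyl)cyclopentanone carrying the C6 carbinol chain at C2 (C6 as in 23) | C=C(Br)[C@H](O[Si](C)(C)C(C)(C)C)C[C@@H]([C@@H](C)[C@H](O[Si](C)(C)C(C)(C)C)[C@H](C=C(C)C)O[Si](C)(C)C(C)(C)C)[C@@H](O)[C@@H]1C(=O)CC[C@H]1[Se]c1ccccc1 | intermediate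
23 | 2-[(1R,2S,3R,4S,5S)-2-[(2R)-3-bromo-2-(TBS-oxy)but-3-en-1-yl]-4,5-bis(TBS-oxy)-1-hydroxy-3,7-dimethyloct-6-en-1-yl]cyclopent-2-en-1-one | C=C(Br)[C@H](O[Si](C)(C)C(C)(C)C)C[C@@H]([C@@H](C)[C@H](O[Si](C)(C)C(C)(C)C)[C@H](C=C(C)C)O[Si](C)(C)C(C)(C)C)[C@@H](O)C1=CCCC1=O | intermediate
24 | cis-fused ketol (1R,5S,6R,7S,9R), C9 TBS ether, C6 free hydroxyl, C4 ketone, C10 methylidene, bis-TBS side chain | C=C1[C@H](O[Si](C)(C)C(C)(C)C)C[C@@H]([C@@H](C)[C@H](O[Si](C)(C)C(C)(C)C)[C@H](C=C(C)C)O[Si](C)(C)C(C)(C)C)[C@@H](O)[C@H]2C(=O)CC[C@@H]12 | intermediate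
25 | C6 TES ether of 24 (cis-fused) | C=C1[C@H](O[Si](C)(C)C(C)(C)C)C[C@@H]([C@@H](C)[C@H](O[Si](C)(C)C(C)(C)C)[C@H](C=C(C)C)O[Si](C)(C)C(C)(C)C)[C@@H](O[Si](CC)(CC)CC)[C@H]2C(=O)CC[C@@H]12 | intermediate
26 | trans-fused ketone (1R,5R,6R,7S,9R), C5 epimer of 25 | C=C1[C@H](O[Si](C)(C)C(C)(C)C)C[C@@H]([C@@H](C)[C@H](O[Si](C)(C)C(C)(C)C)[C@H](C=C(C)C)O[Si](C)(C)C(C)(C)C)[C@@H](O[Si](CC)(CC)CC)[C@@H]2C(=O)CC[C@@H]12 | intermediate
27 | C3=C4 enol triflate of 26 | C=C1[C@H](O[Si](C)(C)C(C)(C)C)C[C@@H]([C@@H](C)[C@H](O[Si](C)(C)C(C)(C)C)[C@H](C=C(C)C)O[Si](C)(C)C(C)(C)C)[C@@H](O[Si](CC)(CC)CC)[C@@H]2C(OS(=O)(=O)C(F)(F)F)=CC[C@@H]12 | intermediate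
28 | tetrasilyl ether of 29 (C6 TES; C9, C12, C13 TBS) | C=C1[C@H](O[Si](C)(C)C(C)(C)C)C[C@@H]([C@@H](C)[C@H](O[Si](C)(C)C(C)(C)C)[C@H](C=C(C)C)O[Si](C)(C)C(C)(C)C)[C@@H](O[Si](CC)(CC)CC)[C@@H]2C(C)=CC[C@@H]12 | intermediate
29 | tetraol (1R,5S,6R,7S,9R,11R,12S,13S) | C=C1[C@H](O)C[C@@H]([C@@H](C)[C@H](O)[C@H](C=C(C)C)O)[C@@H](O)[C@@H]2C(C)=CC[C@@H]12 | intermediate
30 | CNP0194318.1, 9,12,13-triacetate of 29 | C=C1[C@H](OC(C)=O)C[C@@H]([C@@H](C)[C@H](OC(C)=O)[C@H](C=C(C)C)OC(C)=O)[C@@H](O)[C@@H]2C(C)=CC[C@@H]12 | target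

**Summary**

Total step count: 22. Longest linear sequence: 21 steps (steps 1–9 and 11–22; step 10 prepares the stannane).

Steps most likely to fail:

Step 16. The alkenyl radical may be reduced or may take a hydrogen atom from C6 or C11 before the ring closes, or may add to the α face of C1. The fallback replaces the radical by an organocopper conjugate addition. It sets out from 23: Pd(PPh3)4-catalysed bromine–tin exchange with hexamethylditin gives the alkenyltrimethylstannane F1. CuCl in DMF then transfers the alkenyl group from tin to copper, and the alkenylcopper adds intramolecularly to C1 of the hydrogen-bonded enone. Protonation of the enolate on work-up returns to the route at 24.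

Step 18. The equilibrium at C5 may not lie far enough on the trans side, or the enolate may lose the C6 silyloxy group. The fallback moves the equilibration in front of the silylation and runs it through the neutral enol instead of the enolate. It sets out from 24: 2-hydroxypyridine (bifunctional proton-shuttle catalysis) in toluene at 80 °C should equilibrate the free ketol, with neither an alkoxide nor an enolate bearing a β-leaving group formed, to the trans-fused ketol F2. TESOTf and 2,6-lutidine then give 26, where the route is rejoined.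

Step 15. The aldol addition may show poor facial selectivity at C6, because the two carbon substituents on C7 differ only moderately in size, or may be slow with the hindered aldehyde. The fallback sets C6 by reagent control. It sets out from 19: the 2-lithio derivative of 2-bromocyclopent-2-enone ethylene ketal (from the bromo ketal and n-BuLi, −78 °C) adds to the Weinreb amide to give the enone ketal F3. CBS reduction with catecholborane and the oxazaborolidine antipode that delivers 6R gives the allylic alcohol F4, and oxalic acid on wet silica removes the ketal to return to the route at 23.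

**Further compounds**

F1 | step 16 | alkenyltrimethylstannane analogue of 23 (SnMe3 in place of Br) | C=C([Sn](C)(C)C)[C@H](O[Si](C)(C)C(C)(C)C)C[C@@H]([C@@H](C)[C@H](O[Si](C)(C)C(C)(C)C)[C@H](C=C(C)C)O[Si](C)(C)C(C)(C)C)[C@@H](O)C1=CCCC1=O
F2 | step 18 | trans-fused ketol, C5 epimer of 24 | C=C1[C@H](O[Si](C)(C)C(C)(C)C)C[C@@H]([C@@H](C)[C@H](O[Si](C)(C)C(C)(C)C)[C@H](C=C(C)C)O[Si](C)(C)C(C)(C)C)[C@@H](O)[C@@H]2C(=O)CC[C@@H]12
F3 | step 15 | enone ketal: C6 ketone attached to C2 of cyclopent-2-enone ethylene ketal | C=C(Br)[C@H](O[Si](C)(C)C(C)(C)C)C[C@@H]([C@@H](C)[C@H](O[Si](C)(C)C(C)(C)C)[C@H](C=C(C)C)O[Si](C)(C)C(C)(C)C)C(=O)C1=CCCC12OCCO2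
F4 | step 15 | (6R)-allylic alcohol, ethylene ketal of 23 | C=C(Br)[C@H](O[Si](C)(C)C(C)(C)C)C[C@@H]([C@@H](C)[C@H](O[Si](C)(C)C(C)(C)C)[C@H](C=C(C)C)O[Si](C)(C)C(C)(C)C)[C@@H](O)C1=CCCC12OCCO2
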